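**Retrosynthetic overview**
- The target comes from a cis-selective hydride reduction of the C2 ketone and phenol desilylation of an anti-aldol β-hydroxy ketone (a 1-substituted 6,7-dimethoxy-2-tetralone).
- That β-hydroxy ketone comes from a catalytic enantioselective anti-aldol between the C1=C2 trichlorosilyl enolate of 6,7-dimethoxy-2-tetralone and O-silylated 4-hydroxycinnamaldehyde, which sets C1 and C1'.
- The enolate comes from a one-carbon ring expansion (1,2-aryl shift with loss of N2) of 5,6-dimethoxy-1-indanone with (trimethylsilyl)diazomethane, run in the same flask as the aldol.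
- The indanone comes from catechol (O-methylation) and 3-chloropropanoyl chloride; the aldehyde comes from 4-iodophenol (silylated) and acrolein by a Heck reaction.
- Ring order: aromatic ring A is bought; the five-membered ketone ring is closed first and then expanded to the six-membered ring B.

Assumption: the (S,S) antipode of the phosphoramide catalyst is taken to steer the enolate to the Si face of the enal (giving 1R,1'R). I could not confirm this sense from memory; it is checked by Mosher ester analysis on the first batch, and the (R,R) antipode, equally available, is used if the sense is reversed.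

"(S,S)-phosphoramide" below means (4S,5S)-1,3-dimethyl-4,5-diphenyl-2-(piperidin-1-yl)-1,3,2-diazaphospholidine 2-oxide.

**Step 1**
Reactants: 1 benzene-1,2-diol (catechol)
Product: 2 1,2-dimethoxybenzene
Conditions: MeI (2.5 equiv), K2CO3 (3 equiv), acetone, reflux
Reagents that add atoms: iodomethane, CI
Why: Double Williamson ether synthesis of the two phenols; no stereocenter.

**Step 2**
Reactants: 2 1,2-dimethoxybenzene; 3 3-chloropropanoyl chloride
Product: 6 5,6-dimethoxy-2,3-dihydro-1H-inden-1-one, via chloroketone 4 (not isolated), via aryl vinyl ketone 5 (not isolated)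
Conditions: AlCl3 (1.2 equiv), CH2Cl2, 0 °C to rt; then conc. H2SO4 added, CH2Cl2 distilled out, 90 °C; poured on ice
Reagents that add atoms: none
Why: Friedel–Crafts acylation para to one methoxy group, then acid-mediated loss of HCl and Nazarov-type (intramolecular Friedel–Crafts) closure para to the other methoxy group gives only the 5,6-dimethoxy indanone; no stereocenter.

**Step 3**
Reactants: 7 4-iodophenol
Product: 8 tert-butyl(4-iodophenoxy)dimethylsilane
Conditions: TBSCl (1.1 equiv), imidazole (2 equiv), DMF, rt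
Reagents that add atoms: tert-butyldimethylsilyl chloride, CC(C)(C)[Si](C)(C)Cl
Why: Standard silylation of a phenol; the silyl ether masks the acidic OH for the enolate chemistry of step 5.

**Step 4**
Reactants: 8 tert-butyl(4-iodophenoxy)dimethylsilane; 9 prop-2-enal (acrolein)
Product: 10 (2E)-3-[4-(tert-butyldimethylsilyloxy)phenyl]prop-2-enal
Conditions: Pd(OAc)2 (2 mol%), Bu4NCl (1 equiv), NaHCO3 (2.5 equiv), 9 (3 equiv), DMF, 40 °C
Reagents that add atoms: none
Why: Heck reaction under ligand-free Jeffery conditions: oxidative addition of the aryl iodide to zerovalent palladium, syn insertion of acrolein and syn β-hydride elimination give the E enal.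

**Step 5**
Reactants: 6 5,6-dimethoxy-2,3-dihydro-1H-inden-1-one; 11 (trimethylsilyl)diazomethane; 10 (2E)-3-[4-(tert-butyldimethylsilyloxy)phenyl]prop-2-enal
Product: 14 (1R)-1-[(1R,2E)-3-[4-(tert-butyldimethylsilyloxy)phenyl]-1-hydroxyprop-2-en-1-yl]-6,7-dimethoxy-3,4-dihydronaphthalen-2(1H)-one, via trichlorosilyl enolate 12 (not isolated), via trichlorosilyl aldolate 13 (not isolated)
Conditions: SiCl4 (1.2 equiv), (S,S)-phosphoramide (15 mol%), 2,6-di-tert-butyl-4-methylpyridine (10 mol%), 11 (1.2 equiv, 2 M in hexanes, slow addition), CH2Cl2, −40 to 0 °C; volatiles (Me3SiCl, excess SiCl4 and 11) removed in vacuo at 0 °C; then CH2Cl2, −78 °C, 10 (0.7 equiv, slow addition); cold sat. aq NaHCO3; crude 14 used at once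
Reagents that add atoms: silicon tetrachloride, Cl[Si](Cl)(Cl)Cl (its atoms stay only in the non-isolated 12 and 13 and are lost on work-up)
Why: Proposed new method: SiCl4 activated by the phosphoramide (a cationic trichlorosilyl Lewis acid) should activate the indanone carbonyl for addition of 11, the electron-rich aryl carbon (para to a methoxy group) then migrates with loss of N2 (Tiffeneau–Demjanov-type ring expansion; closest known reaction: BF3·OEt2-, AlMe3- or Sc(OTf)3-promoted homologation of ketones with 11), and the resulting β-silyl oxocarbenium ion gives up Me3Si+ to chloride so that the C1=C2 trichlorosilyl enolate 12 forms directly instead of the usual α-silyl ketone or trimethylsilyl enol ether and cannot be homologated twice; the same phosphoramide then catalyses the known Lewis-base-catalysed aldol of trichlorosilyl enolates, where the ring-locked E enolate reacts through a chair transition state on hexacoordinate silicon to give the anti C1/C1' relationship and the catalyst chirality selects the Si face of the enal (1R,1'R).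

**Step 6**
Reactants: 14 (1R)-1-[(1R,2E)-3-[4-(tert-butyldimethylsilyloxy)phenyl]-1-hydroxyprop-2-en-1-yl]-6,7-dimethoxy-3,4-dihydronaphthalen-2(1H)-one
Product: 16 (1S,2R)-1-[(1R,2E)-1-hydroxy-3-(4-hydroxyphenyl)prop-2-en-1-yl]-6,7-dimethoxy-1,2,3,4-tetrahydronaphthalen-2-ol, via silyl-protected diol 15 (not isolated)
Conditions: LiBH(s-Bu)3 (3 equiv), THF, −78 °C; MeOH quench; then Bu4NF (3 equiv), 0 °C to rt; aq NH4Cl
Reagents that add atoms: none
Why: The bulky hydride attacks the C2 carbonyl from the face opposite the C1 side chain (steric approach control, as in tri-sec-butylborohydride reductions of 2-substituted cyclohexanones and 1-substituted 2-tetralones), giving the cis (2R) alcohol, which is the 1,3-anti diol; fluoride then cleaves the aryl silyl ether without touching the allylic alcohol.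

**Compound list**
1 | benzene-1,2-diol (catechol) | Oc1ccccc1O | starting material
2 | 1,2-dimethoxybenzene | COc1ccccc1OC | intermediate
3 | 3-chloropropanoyl chloride | ClCCC(Cl)=O | starting material
4 | 3-chloro-1-(3,4-dimethoxyphenyl)propan-1-one | COc1ccc(cc1OC)C(=O)CCCl | intermediate
5 | 1-(3,4-dimethoxyphenyl)prop-2-en-1-one | COc1ccc(cc1OC)C(=O)C=C | intermediate
6 | 5,6-dimethoxy-2,3-dihydro-1H-inden-1-one | COc1cc2c(cc1OC)C(=O)CC2 | intermediate
7 | 4-iodophenol | Oc1ccc(I)cc1 | starting material
8 | tert-butyl(4-iodophenoxy)dimethylsilane | CC(C)(C)[Si](C)(C)Oc1ccc(I)cc1 | intermediate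
9 | prop-2-enal (acrolein) | C=CC=O | starting material
10 | (2E)-3-[4-(tert-butyldimethylsilyloxy)phenyl]prop-2-enal | CC(C)(C)[Si](C)(C)Oc1ccc(/C=C/C=O)cc1 | intermediate
11 | (trimethylsilyl)diazomethane | C[Si](C)(C)C=[N+]=[N-] | starting material
12 | trichloro[(6,7-dimethoxy-3,4-dihydronaphthalen-2-yl)oxy]silane | COc1cc2c(cc1OC)C=C(O[Si](Cl)(Cl)Cl)CC2 | intermediate
13 | (1R)-1-[(1R,2E)-3-[4-(tert-butyldimethylsilyloxy)phenyl]-1-(trichlorosilyloxy)prop-2-en-1-yl]-6,7-dimethoxy-3,4-dihydronaphthalen-2(1H)-one | COc1cc2c(cc1OC)[C@H]([C@H](O[Si](Cl)(Cl)Cl)/C=C/c1ccc(O[Si](C)(C)C(C)(C)C)cc1)C(=O)CC2 | intermediate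
14 | (1R)-1-[(1R,2E)-3-[4-(tert-butyldimethylsilyloxy)phenyl]-1-hydroxyprop-2-en-1-yl]-6,7-dimethoxy-3,4-dihydronaphthalen-2(1H)-one | COc1cc2c(cc1OC)[C@H]([C@H](O)/C=C/c1ccc(O[Si](C)(C)C(C)(C)C)cc1)C(=O)CC2 | intermediate
15 | (1S,2R)-1-[(1R,2E)-3-[4-(tert-butyldimethylsilyloxy)phenyl]-1-hydroxyprop-2-en-1-yl]-6,7-dimethoxy-1,2,3,4-tetrahydronaphthalen-2-ol | COc1cc2c(cc1OC)[C@H]([C@H](O)/C=C/c1ccc(O[Si](C)(C)C(C)(C)C)cc1)[C@H](O)CC2 | intermediate
16 | (1S,2R)-1-[(1R,2E)-1-hydroxy-3-(4-hydroxyphenyl)prop-2-en-1-yl]-6,7-dimethoxy-1,2,3,4-tetrahydronaphthalen-2-ol (CNP0142972.1) | COc1cc2c(cc1OC)[C@H]([C@H](O)/C=C/c1ccc(O)cc1)[C@H](O)CC2 | target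

**Total step count:** 6. **Longest linear sequence:** 4 (steps 1, 2, 5, 6, or steps 3, 4, 5, 6).

**Three steps most likely to fail**

Step 5 (the proposed new step). The activated SiCl4 may be too weak a Lewis acid for the electron-rich aryl ketone, or 11 may decompose before it adds. The fallback uses known chemistry and sets out from 6. The established BF3·OEt2-promoted homologation with 11 (CH2Cl2, −78 °C) gives racemic 1-(trimethylsilyl)-6,7-dimethoxy-3,4-dihydronaphthalen-2(1H)-one F1, which is protodesilylated on aqueous work-up to 6,7-dimethoxy-3,4-dihydronaphthalen-2(1H)-one F2. Silylation with Me3SiCl, Et3N and NaI in MeCN gives the conjugated enol ether [(6,7-dimethoxy-3,4-dihydronaphthalen-2-yl)oxy]trimethylsilane F3. The known trans-silylation with SiCl4 and catalytic Hg(OAc)2 then gives the trichlorosilyl enolate, so the route is rejoined at 12; the phosphoramide-catalysed aldol with 10 follows as in step 5.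

Step 6. The free β-hydroxy ketone may undergo retro-aldol or C1 epimerisation as its alkoxide, or a chelated pathway may erode the cis selectivity. The fallback sets out from 14. Silylation with Et3SiOTf and 2,6-lutidine (CH2Cl2, −78 °C) gives (1R)-1-[(1R,2E)-3-[4-(tert-butyldimethylsilyloxy)phenyl]-1-(triethylsilyloxy)prop-2-en-1-yl]-6,7-dimethoxy-3,4-dihydronaphthalen-2(1H)-one F4, which can no longer chelate or fragment. Reduction with LiBH(s-Bu)3 (THF, −78 °C) gives (1S,2R)-1-[(1R,2E)-3-[4-(tert-butyldimethylsilyloxy)phenyl]-1-(triethylsilyloxy)prop-2-en-1-yl]-6,7-dimethoxy-1,2,3,4-tetrahydronaphthalen-2-ol F5. Bu4NF in THF removes both silyl groups and comes back to the route at 16.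

Step 4. Acrolein may polymerise, or the aryl silyl ether may be partly cleaved under the basic phase-transfer conditions. The fallback sets out from 8. A Heck reaction with methyl prop-2-enoate (Pd(OAc)2, P(o-tol)3, Et3N, DMF, 90 °C) gives methyl (2E)-3-[4-(tert-butyldimethylsilyloxy)phenyl]prop-2-enoate F6. Reduction with i-Bu2AlH (CH2Cl2, −78 °C) gives (2E)-3-[4-(tert-butyldimethylsilyloxy)phenyl]prop-2-en-1-ol F7, and oxidation with MnO2 (CH2Cl2, rt) comes back to the route at 10.

**Further compounds**
F1 | step 5 | 1-(trimethylsilyl)-6,7-dimethoxy-3,4-dihydronaphthalen-2(1H)-one (racemic) | COc1cc2c(cc1OC)C([Si](C)(C)C)C(=O)CC2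
F2 | step 5 | 6,7-dimethoxy-3,4-dihydronaphthalen-2(1H)-one | COc1cc2c(cc1OC)CC(=O)CC2
F3 | step 5 | [(6,7-dimethoxy-3,4-dihydronaphthalen-2-yl)oxy]trimethylsilane | COc1cc2c(cc1OC)C=C(O[Si](C)(C)C)CC2
F4 | step 6 | (1R)-1-[(1R,2E)-3-[4-(tert-butyldimethylsilyloxy)phenyl]-1-(triethylsilyloxy)prop-2-en-1-yl]-6,7-dimethoxy-3,4-dihydronaphthalen-2(1H)-one | COc1cc2c(cc1OC)[C@H]([C@H](O[Si](CC)(CC)CC)/C=C/c1ccc(O[Si](C)(C)C(C)(C)C)cc1)C(=O)CC2
F5 | step 6 | (1S,2R)-1-[(1R,2E)-3-[4-(tert-butyldimethylsilyloxy)phenyl]-1-(triethylsilyloxy)prop-2-en-1-yl]-6,7-dimethoxy-1,2,3,4-tetrahydronaphthalen-2-ol | COc1cc2c(cc1OC)[C@H]([C@H](O[Si](CC)(CC)CC)/C=C/c1ccc(O[Si](C)(C)C(C)(C)C)cc1)[C@H](O)CC2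
F6 | step 4 | methyl (2E)-3-[4-(tert-butyldimethylsilyloxy)phenyl]prop-2-enoate | COC(=O)/C=C/c1ccc(O[Si](C)(C)C(C)(C)C)cc1
F7 | step 4 | (2E)-3-[4-(tert-butyldimethylsilyloxy)phenyl]prop-2-en-1-ol | OC/C=C/c1ccc(O[Si](C)(C)C(C)(C)C)cc1
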